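We choose to reckon these flasks by hand, from a ratio of two rates in which the reagent cancels.

    substrate + reagent → first product (k1 = 185 M⁻¹ s⁻¹)
    reagent + first product → bis adduct (k2 = 82.6 M⁻¹ s⁻¹)
    reagent + bis adduct → tris adduct (k3 = 521 M⁻¹ s⁻¹)
    crystals ⇌ bis adduct, rate k4*(cs4 - [bis adduct]) while solid is left; crystals form when [bis adduct] > cs4 (cs4 = 0.019 mM, k4 = 32.0 s⁻¹)

all flasks: time 4.0 s

| flask | substrate | reagent | remark |
|---|---|---|---|
| epsilon | 1.0 mM | 4.00 equiv | everything together at the start |
| beta | 1.0 mM | 4.00 equiv (fed, over 1.5 s) | all else is in the flask from the start; the feed brings no volume worth counting |
| eta | 1.0 mM (fed, over 1.5 s) | 4.00 equiv | all else is in the flask from the start; the feed brings no volume worth counting |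

- the best flask by amount of bis adduct, in percent of the substrate charged; "all alike" if 1.5 percentage points covers them all (epsilon / beta / eta / all alike)
- amount of bis adduct at the end, in percent of the substrate charged, epsilon
- amount of bis adduct at the end, in percent of the substrate charged, beta
- amount of bis adduct at the end, in percent of the substrate charged, eta

- bis adduct is meant together with its crystals
- solid, in amounts per volume of the solution: crystals
- run time (epsilon): 4.0 s

The second and third steps both carry c(reagent), so the rate of the third over the rate of the second is its rate constant times c(bis adduct), over the second rate constant times c(first product). While crystals stand, c(bis adduct) lies near 0.019 mM. So we carry the leak level, the third rate constant times the solubility over the second rate constant, 0.120 mM. Divided by c(first product), it gives the tris adduct made per bis adduct passing the second step.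

For c(first product) in epsilon we treat the first two steps as pseudo-first-order. The reagent falls, though, so we hold it at a mean of 3.00 mM, which gives 0.555 s⁻¹ and 0.248 s⁻¹. After 4.0 s, 47.4% stands as first product and 41.7% has passed the second step. The leak level takes 25.3% of that on to tris adduct.

Is the mean fair? This reckoning spends 1.41 mM of reagent by the end, and a mean spend of 1.00 mM is more than the plain midpoint of that, which suits a spend that slows.

A harder doubt is that crystals grow from supersaturation, so c(bis adduct) must stand above the solubility. Balancing the second step's supply against the crystal term and the third step gives 0.0216 mM, above 0.019 mM. The leak then rises to 28.7%, and we commit to 29.7% for epsilon.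

Either feed delays the charge by 0.750 s on average, so we reckon beta and eta alike at 3.25 s. That leaves 51.0% as first product, 32.5% past it, and 23.7% bis adduct. This gap of 6 percentage points to epsilon is wider than the margin.

The forecast says 31% for epsilon, 24.5% for beta and 27% for eta, with epsilon best, and it expects “a small, steady leak of dissolved bis goes on to tris”. Unlike our level pair, it puts eta above beta.

The simulation gives 30.8% in epsilon, 25.0% in beta and 24.2% in eta, so epsilon leads. In epsilon at 4.00 s, 0.467 mM of first product against the leak level gives a rate ratio of 25.7%, and tris adduct stands at 28.7% of what has passed the second step. The neighbouring flask, eta's recipe with 4.0 mM of substrate, holds 0.534 mM of first product at 4.00 s, which gives a ratio of 22.5%, and its tris adduct stands at 24.6% of what has passed the second step.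

(The constants are made up; the result is computed.)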